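The lactone is cut at its two exocyclic bonds, C4–CH2(ring A) and C3–CH2(ring B). The key step exploits that C4 (β to the C2 carbonyl) and C3 (α to it) carry trans arylmethyl groups and that C5 is an OCH2 which can be carried as a chiral acetal: a lithiated ring-A aryl dithiane adds to C4 of (5R)-5-menthyloxyfuran-2(5H)-one and the resulting enolate is benzylated at C3 by a ring-B benzylic bromide, forming both bonds and both stereocentres in one flask. Its precursors are that butenolide, an O-benzyl ring-A dithiane and an O-silyl ring-B bromide. The threo ring-C side chain is added afterwards by a glycolate syn-aldol.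

Key step: step 7

Labels: lactone O1, C2 (C=O), C3, C4, C5; ring A = aryl of the C4 arylmethyl group, ring B = aryl of the C3 arylmethyl group, ring C = aryl of the glycerol side chain (C7 carbinol, C8 ether carbon, C9 CH2OH).
Assumption: (S)-4-benzyl-3-(chloroacetyl)oxazolidin-2-one (19) is taken as a purchasable reagent.

Step 1
Reactants: 1 furfural
Product: 3 5-hydroxyfuran-2(5H)-one (racemic), via furan endoperoxide 2 (not isolated)
Conditions: O2, hν (visible), methylene blue (cat.), MeOH, rt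
Reagents that add atoms: oxygen, O=O
Why: Sensitised photo-oxygenation, in which singlet oxygen adds across C2/C5 of the furan in a [4+2] cycloaddition and methanolysis of endoperoxide 2 expels the formyl carbon as methyl formate, leaving the racemic hydroxybutenolide.

Step 2
Reactants: 3 5-hydroxyfuran-2(5H)-one; 4 (−)-menthol
Product: 5 (5R)-5-[(1R,2S,5R)-menthyloxy]furan-2(5H)-one
Conditions: CSA (cat.), toluene, reflux (Dean–Stark); crystallisation from petroleum ether, mother liquor re-equilibrated with CSA and recrystallised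
Reagents that add atoms: none
Why: Acid-catalysed acetalisation of the lactol (via the oxocarbenium ion) gives both C5 epimers, of which the (5R) epimer derived from (−)-menthol is the crystalline one, and because the acetal carbon epimerises under acid the C5 centre is set by crystallisation-driven equilibration.

Step 3
Reactants: 6 4-(benzyloxy)-3-methoxybenzaldehyde
Product: 7 2-[4-(benzyloxy)-3-methoxyphenyl]-1,3-dithiane
Conditions: HS(CH2)3SH, BF3·OEt2, CH2Cl2, 0 °C to rt
Reagents that add atoms: propane-1,3-dithiol, SCCCS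
Why: Lewis-acid dithioacetalisation of an aromatic aldehyde is routine, spares the benzyl ether and turns the ring-A benzylic carbon into an acyl-anion equivalent (Corey–Seebach umpolung).

Step 4
Reactants: 8 vanillin
Product: 9 4-[(tert-butyldimethylsilyl)oxy]-3-methoxybenzaldehyde
Conditions: TBSCl, imidazole, DMF, rt
Reagents that add atoms: tert-butyldimethylsilyl chloride, CC(C)(C)[Si](C)(C)Cl
Why: Imidazole-mediated silylation of the phenol gives a base-labile aryl silyl ether, chosen so that the ring-B phenol is released later by the hydroxide of step 8 without a separate deprotection.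

Step 5
Reactants: 9 4-[(tert-butyldimethylsilyl)oxy]-3-methoxybenzaldehyde
Product: 10 {4-[(tert-butyldimethylsilyl)oxy]-3-methoxyphenyl}methanol
Conditions: NaBH4, MeOH, 0 °C, short reaction time
Reagents that add atoms: none
Why: Borohydride reduction of an aromatic aldehyde is fast at 0 °C, so the aryl silyl ether should survive the brief exposure.

Step 6
Reactants: 10 {4-[(tert-butyldimethylsilyl)oxy]-3-methoxyphenyl}methanol
Product: 11 [4-(bromomethyl)-2-methoxyphenoxy](tert-butyl)dimethylsilane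
Conditions: PBr3, Et2O, 0 °C; used crude at once
Reagents that add atoms: phosphorus tribromide, BrP(Br)Br
Why: Bromination of an electron-rich benzylic alcohol through its phosphite ester proceeds under mild conditions, and the labile p-siloxybenzyl bromide is taken directly into the next step.

Step 7
Reactants: 7 2-[4-(benzyloxy)-3-methoxyphenyl]-1,3-dithiane; 5 (5R)-5-[(1R,2S,5R)-menthyloxy]furan-2(5H)-one; 11 [4-(bromomethyl)-2-methoxyphenoxy](tert-butyl)dimethylsilane
Product: 14 (3R,4R,5R)-4-{2-[4-(benzyloxy)-3-methoxyphenyl]-1,3-dithian-2-yl}-3-{4-[(tert-butyldimethylsilyl)oxy]-3-methoxybenzyl}-5-[(1R,2S,5R)-menthyloxy]dihydrofuran-2(3H)-one, via lithiated dithiane 12 (not isolated), via lithium enolate 13 (not isolated)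
Conditions: 7, n-BuLi, THF, −78 to −30 °C; 5, −78 °C; then 11, DMPU, −78 °C to rt
Reagents that add atoms: none
Why: n-BuLi removes the dithiane C2–H of 7 to give the sulfur-stabilised benzylic anion 12, which adds in Michael fashion to C4 of butenolide 5 to leave lithium enolate 13, and 13 is then C-benzylated at C3 by bromide 11 in an SN2 step, so two exocyclic C–C bonds form in one flask and no ring is closed. The closest known reaction type is the tandem conjugate addition–enolate alkylation of 5-alkoxyfuran-2(5H)-ones with 2-aryl-1,3-dithiane anions, as used for dibenzylbutyrolactone lignans. C4 is controlled by the C5 acetal, since the anion approaches the flat butenolide on the face opposite the menthyloxy group and gives the 4,5-trans relationship. C3 is controlled by C4, since the bulky dithianyl group shields its own face of the enolate and the bromide enters trans to it. The step needs 1,4- over 1,2-addition, which the soft, hindered aryl dithiane anion and the unhindered β-carbon secure, and C-alkylation faster than proton transfer, which the reactive benzylic bromide with DMPU secures. The ring assignment is fixed by construction because ring A arrives in the nucleophile and ring B in the electrophile.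

Step 8
Reactants: 14 (3R,4R,5R)-tandem adduct
Product: 17 (3R,4R)-4-{2-[4-(benzyloxy)-3-methoxyphenyl]-1,3-dithian-2-yl}-3-(4-hydroxy-3-methoxybenzyl)dihydrofuran-2(3H)-one, via formyl carboxylate 15 (not isolated), via hydroxy carboxylate 16 (not isolated)
Conditions: KOH, NaBH4, EtOH/H2O, rt; then aq. HCl to pH 1, rt
Reagents that add atoms: none
Why: Saponification opens the lactone acetal to the carboxylate and the C5 aldehyde with loss of menthol, borohydride reduces that aldehyde in situ before it can epimerise, the ethanolic KOH also cleaves the aryl silyl ether, and acidification relactonises onto the original C2 carboxyl (γ-lactonisation), so the carbonyl stays next to C3 and neither stereocentre is touched.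

Step 9
Reactants: 17 (3R,4R)-dithianyl phenol lactone
Product: 18 (3R,4R)-4-[4-(benzyloxy)-3-methoxybenzyl]-3-(4-hydroxy-3-methoxybenzyl)dihydrofuran-2(3H)-one
Conditions: NiCl2·6H2O, NaBH4, MeOH/THF, 0 °C
Reagents that add atoms: none
Why: Reductive desulfurisation with nickel boride Ni2B generated in situ cleaves both benzylic C–S bonds to give the ring-A CH2, and at 0 °C it is expected to spare the benzyl ether, the lactone and the C4 configuration.

Step 10
Reactants: 18 (3R,4R)-ring-A-O-benzyl lactone phenol; 19 (S)-4-benzyl-3-(chloroacetyl)oxazolidin-2-one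
Product: 20 (S)-4-benzyl-3-[2-(4-{[(3R,4R)-4-(4-benzyloxy-3-methoxybenzyl)-2-oxotetrahydrofuran-3-yl]methyl}-2-methoxyphenoxy)acetyl]oxazolidin-2-one
Conditions: K2CO3, DMF, rt
Reagents that add atoms: none
Why: Williamson etherification, in which the only free phenol (ring B, ring A being benzylated) displaces chloride from the strongly SN2-activated α-chloro imide under conditions too mild to open the lactone.

Step 11
Reactants: 20 ring-B aryloxyacetyl imide; 6 4-(benzyloxy)-3-methoxybenzaldehyde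
Product: 23 (S)-4-benzyl-3-[(2S,3R)-3-(4-benzyloxy-3-methoxyphenyl)-2-(4-{[(3R,4R)-4-(4-benzyloxy-3-methoxybenzyl)-2-oxotetrahydrofuran-3-yl]methyl}-2-methoxyphenoxy)-3-hydroxypropanoyl]oxazolidin-2-one, via boron enolate 21 (not isolated), via boron aldolate 22 (not isolated)
Conditions: Bu2BOTf, iPr2NEt, CH2Cl2, −78 to 0 °C; 6, −78 to 0 °C; then pH 7 buffer, MeOH, 30% H2O2, 0 °C
Reagents that add atoms: none
Why: Evans boron syn-aldol, in which Bu2BOTf/iPr2NEt enolises only the imide (not the lactone) to the Z-enolate 21, the chair Zimmerman–Traxler transition state gives the syn relationship of C7 and C8, and the benzyl group of the (S)-auxiliary directs the aldehyde to one enolate face so that the (2S,3R) adduct, the precursor of the (7R,8R) threo unit, should result.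

Step 12
Reactants: 23 syn-aldol imide
Product: 25 (3R,4R)-4-[4-(benzyloxy)-3-methoxybenzyl]-3-(4-{[(1R,2R)-1-(4-benzyloxy-3-methoxyphenyl)-1,3-dihydroxypropan-2-yl]oxy}-3-methoxybenzyl)dihydrofuran-2(3H)-one, via hydroxy aldehyde 24 (not isolated)
Conditions: NaBH4, THF/H2O (4:1), 0 °C to rt
Reagents that add atoms: none
Why: Reductive cleavage of the activated N-acyl oxazolidinone by NaBH4 in wet THF proceeds through aldehyde 24 to the primary alcohol, whereas the much less electrophilic γ-lactone should be left intact (LiBH4 is avoided because it would reduce the lactone as well), and no stereocentre is involved.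

Step 13
Reactants: 25 bis-benzyl ether diol
Product: 26 (3R,4R)-3-(4-{[(1R,2R)-1,3-dihydroxy-1-(4-hydroxy-3-methoxyphenyl)propan-2-yl]oxy}-3-methoxybenzyl)-4-(4-hydroxy-3-methoxybenzyl)dihydrofuran-2(3H)-one
Conditions: H2 (1 atm), 10% Pd/C, EtOAc/EtOH, rt, stopped at full debenzylation
Reagents that add atoms: none
Why: Catalytic hydrogenolysis removes the two aryl benzyl ethers (rings A and C) under neutral conditions, under which the lactone, the alkyl aryl ether and the secondary benzylic alcohol should persist.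

Compound list
1 | furfural (furan-2-carbaldehyde) | O=Cc1ccco1 | starting material
2 | 2,3,7-trioxabicyclo[2.2.1]hept-5-ene-1-carbaldehyde, singlet-oxygen adduct of furfural (racemic) | O=CC12C=CC(OO1)O2 | intermediate
3 | 5-hydroxyfuran-2(5H)-one (racemic) | O=C1C=CC(O)O1 | intermediate
4 | (−)-menthol, (1R,2S,5R)-2-isopropyl-5-methylcyclohexan-1-ol | C[C@@H]1CC[C@H]([C@@H](C1)O)C(C)C | starting material
5 | (5R)-5-[(1R,2S,5R)-menthyloxy]furan-2(5H)-one | O=C1C=C[C@H](O[C@@H]2C[C@H](C)CC[C@H]2C(C)C)O1 | intermediate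
6 | 4-(benzyloxy)-3-methoxybenzaldehyde | COc1cc(C=O)ccc1OCc1ccccc1 | starting material
7 | 2-[4-(benzyloxy)-3-methoxyphenyl]-1,3-dithiane | COc1cc(C2SCCCS2)ccc1OCc1ccccc1 | intermediate
8 | vanillin (4-hydroxy-3-methoxybenzaldehyde) | COc1cc(C=O)ccc1O | starting material
9 | 4-[(tert-butyldimethylsilyl)oxy]-3-methoxybenzaldehyde | COc1cc(C=O)ccc1O[Si](C)(C)C(C)(C)C | intermediate
10 | {4-[(tert-butyldimethylsilyl)oxy]-3-methoxyphenyl}methanol | COc1cc(CO)ccc1O[Si](C)(C)C(C)(C)C | intermediate
11 | [4-(bromomethyl)-2-methoxyphenoxy](tert-butyl)dimethylsilane | COc1cc(CBr)ccc1O[Si](C)(C)C(C)(C)C | intermediate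
12 | 2-lithio-2-[4-(benzyloxy)-3-methoxyphenyl]-1,3-dithiane | [Li]C1(SCCCS1)c1ccc(OCc2ccccc2)c(OC)c1 | intermediate
13 | lithium enolate of (4R,5R)-4-{2-[4-(benzyloxy)-3-methoxyphenyl]-1,3-dithian-2-yl}-5-[(1R,2S,5R)-menthyloxy]dihydrofuran-2(3H)-one | [Li]OC1=C[C@@H](C2(SCCCS2)c2ccc(OCc3ccccc3)c(OC)c2)[C@H](O[C@@H]2C[C@H](C)CC[C@H]2C(C)C)O1 | intermediate
14 | (3R,4R,5R)-4-{2-[4-(benzyloxy)-3-methoxyphenyl]-1,3-dithian-2-yl}-3-{4-[(tert-butyldimethylsilyl)oxy]-3-methoxybenzyl}-5-[(1R,2S,5R)-menthyloxy]dihydrofuran-2(3H)-one (3,4-trans, 4,5-trans) | COc1cc(C2(SCCCS2)[C@H]2[C@H](O[C@@H]3C[C@H](C)CC[C@H]3C(C)C)OC(=O)[C@@H]2Cc2ccc(O[Si](C)(C)C(C)(C)C)c(OC)c2)ccc1OCc1ccccc1 | intermediate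
15 | potassium (2R,3R)-3-{2-[4-(benzyloxy)-3-methoxyphenyl]-1,3-dithian-2-yl}-2-{4-[(tert-butyldimethylsilyl)oxy]-3-methoxybenzyl}-4-oxobutanoate | COc1cc(C2(SCCCS2)[C@@H](C=O)[C@@H](Cc2ccc(O[Si](C)(C)C(C)(C)C)c(OC)c2)C([O-])=O)ccc1OCc1ccccc1.[K+] | intermediate
16 | dipotassium salt (carboxylate and ring-B phenoxide) of (2R,3R)-3-{2-[4-(benzyloxy)-3-methoxyphenyl]-1,3-dithian-2-yl}-4-hydroxy-2-(4-hydroxy-3-methoxybenzyl)butanoic acid | COc1cc(C2(SCCCS2)[C@@H](CO)[C@@H](Cc2ccc([O-])c(OC)c2)C([O-])=O)ccc1OCc1ccccc1.[K+].[K+] | intermediate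
17 | (3R,4R)-4-{2-[4-(benzyloxy)-3-methoxyphenyl]-1,3-dithian-2-yl}-3-(4-hydroxy-3-methoxybenzyl)dihydrofuran-2(3H)-one | COc1cc(C2(SCCCS2)[C@H]2COC(=O)[C@@H]2Cc2ccc(O)c(OC)c2)ccc1OCc1ccccc1 | intermediate
18 | (3R,4R)-4-[4-(benzyloxy)-3-methoxybenzyl]-3-(4-hydroxy-3-methoxybenzyl)dihydrofuran-2(3H)-one | COc1cc(C[C@H]2COC(=O)[C@@H]2Cc2ccc(O)c(OC)c2)ccc1OCc1ccccc1 | intermediate
19 | (S)-4-benzyl-3-(chloroacetyl)oxazolidin-2-one | O=C(CCl)N1[C@@H](Cc2ccccc2)COC1=O | starting material
20 | (S)-4-benzyl-3-[2-(4-{[(3R,4R)-4-(4-benzyloxy-3-methoxybenzyl)-2-oxotetrahydrofuran-3-yl]methyl}-2-methoxyphenoxy)acetyl]oxazolidin-2-one | COc1cc(C[C@H]2COC(=O)[C@@H]2Cc2ccc(OCC(=O)N3[C@@H](Cc4ccccc4)COC3=O)c(OC)c2)ccc1OCc1ccccc1 | intermediate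
21 | (Z)-dibutylboron enolate of 20 (O–BBu2 cis to the aryloxy group) | COc1cc(C[C@H]2COC(=O)[C@@H]2Cc2ccc(O/C=C(\OB(CCCC)CCCC)N3[C@@H](Cc4ccccc4)COC3=O)c(OC)c2)ccc1OCc1ccccc1 | intermediate
22 | dibutylboron aldolate of 23 (O–BBu2 on the C7 oxygen) | COc1cc(C[C@H]2COC(=O)[C@@H]2Cc2ccc(O[C@H](C(=O)N3[C@@H](Cc4ccccc4)COC3=O)[C@H](OB(CCCC)CCCC)c3ccc(OCc4ccccc4)c(OC)c3)c(OC)c2)ccc1OCc1ccccc1 | intermediate
23 | (S)-4-benzyl-3-[(2S,3R)-3-(4-benzyloxy-3-methoxyphenyl)-2-(4-{[(3R,4R)-4-(4-benzyloxy-3-methoxybenzyl)-2-oxotetrahydrofuran-3-yl]methyl}-2-methoxyphenoxy)-3-hydroxypropanoyl]oxazolidin-2-one | COc1cc(C[C@H]2COC(=O)[C@@H]2Cc2ccc(O[C@H](C(=O)N3[C@@H](Cc4ccccc4)COC3=O)[C@H](O)c3ccc(OCc4ccccc4)c(OC)c3)c(OC)c2)ccc1OCc1ccccc1 | intermediate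
24 | (2S,3R)-3-(4-benzyloxy-3-methoxyphenyl)-2-(4-{[(3R,4R)-4-(4-benzyloxy-3-methoxybenzyl)-2-oxotetrahydrofuran-3-yl]methyl}-2-methoxyphenoxy)-3-hydroxypropanal | COc1cc(C[C@H]2COC(=O)[C@@H]2Cc2ccc(O[C@H](C=O)[C@H](O)c3ccc(OCc4ccccc4)c(OC)c3)c(OC)c2)ccc1OCc1ccccc1 | intermediate
25 | (3R,4R)-4-[4-(benzyloxy)-3-methoxybenzyl]-3-(4-{[(1R,2R)-1-(4-benzyloxy-3-methoxyphenyl)-1,3-dihydroxypropan-2-yl]oxy}-3-methoxybenzyl)dihydrofuran-2(3H)-one | COc1cc(C[C@H]2COC(=O)[C@@H]2Cc2ccc(O[C@H](CO)[C@H](O)c3ccc(OCc4ccccc4)c(OC)c3)c(OC)c2)ccc1OCc1ccccc1 | intermediate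
26 | (3R,4R)-3-(4-{[(1R,2R)-1,3-dihydroxy-1-(4-hydroxy-3-methoxyphenyl)propan-2-yl]oxy}-3-methoxybenzyl)-4-(4-hydroxy-3-methoxybenzyl)dihydrofuran-2(3H)-one (CNP0305334.1) | COc1cc(C[C@H]2COC(=O)[C@@H]2Cc2ccc(O[C@H](CO)[C@H](O)c3ccc(O)c(OC)c3)c(OC)c2)ccc1O | target

Total step count: 13. Longest linear sequence: 10 steps (steps 4–13, from vanillin 8).

Steps most likely to fail

Step 7. The one-pot sequence may break down through 1,2-addition of the anion, proton transfer to the enolate before it is benzylated, or decay of the labile bromide, so that the second C–C bond is not formed cleanly. Fallback: the two bond formations are uncoupled. Setting out from 5 and 7, anion 12 is added to 5 as before but the enolate is quenched with NH4Cl to isolate the mono-adduct (4R,5R)-4-{2-[4-(benzyloxy)-3-methoxyphenyl]-1,3-dithian-2-yl}-5-[(1R,2S,5R)-menthyloxy]dihydrofuran-2(3H)-one F1. After purification F1 is re-enolised with LDA (THF, −78 °C) to 13 and benzylated with 11 in the presence of DMPU, a separate lactone-enolate alkylation that should again enter trans to the C4 group. The route is rejoined at 14.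

Step 12. Chemoselectivity may be lost through hydride attack on the lactone, or the basic medium may trigger retro-aldol cleavage before the imide is reduced. Fallback: setting out from 23, the auxiliary is removed hydrolytically (LiOH, H2O2, THF/H2O, 0 °C; Na2SO3; acidification to pH 2 so that any opened lactone recloses) to give (2S,3R)-3-(4-benzyloxy-3-methoxyphenyl)-2-(4-{[(3R,4R)-4-(4-benzyloxy-3-methoxybenzyl)-2-oxotetrahydrofuran-3-yl]methyl}-2-methoxyphenoxy)-3-hydroxypropanoic acid F2. Its free carboxyl group is then reduced with BH3·SMe2 (THF, 0 °C to rt), which reduces carboxylic acids far faster than lactones. The route is rejoined at 25.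

Step 11. Enolisation may be incomplete or unselective because Bu2BOTf is sequestered by the lactone and ether oxygens, with erosion of syn or facial selectivity. Fallback: the aldol is run on a more easily enolised and more easily cleaved auxiliary through a titanium enolate.
- Setting out from 18, the phenol is alkylated with tert-butyl bromoacetate (K2CO3, acetone) to tert-butyl 2-(4-{[(3R,4R)-4-(4-benzyloxy-3-methoxybenzyl)-2-oxotetrahydrofuran-3-yl]methyl}-2-methoxyphenoxy)acetate F3.
- TFA/CH2Cl2 releases 2-(4-{[(3R,4R)-4-(4-benzyloxy-3-methoxybenzyl)-2-oxotetrahydrofuran-3-yl]methyl}-2-methoxyphenoxy)acetic acid F4.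
- EDC·HCl/DMAP coupling with (S)-4-benzylthiazolidine-2-thione gives (S)-4-benzyl-3-[2-(ring-B aryloxy)acetyl]thiazolidine-2-thione F5.
- The chlorotitanium enolate of F5 (TiCl4, iPr2NEt, NMP, CH2Cl2, −78 °C), in the non-chelated regime that gives the same syn sense as the boron aldol, is combined with 6 to give the (2S,3R) syn-aldol thiazolidinethione F6.
- NaBH4 (THF/EtOH, 0 °C) cleaves the very reactive thione imide in the presence of the lactone, and the route is rejoined at 25.

Further compounds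
F1 | step 7 | (4R,5R)-4-{2-[4-(benzyloxy)-3-methoxyphenyl]-1,3-dithian-2-yl}-5-[(1R,2S,5R)-menthyloxy]dihydrofuran-2(3H)-one | COc1cc(C2(SCCCS2)[C@H]2[C@H](O[C@@H]3C[C@H](C)CC[C@H]3C(C)C)OC(=O)C2)ccc1OCc1ccccc1
F2 | step 12 | (2S,3R)-3-(4-benzyloxy-3-methoxyphenyl)-2-(4-{[(3R,4R)-4-(4-benzyloxy-3-methoxybenzyl)-2-oxotetrahydrofuran-3-yl]methyl}-2-methoxyphenoxy)-3-hydroxypropanoic acid | COc1cc(C[C@H]2COC(=O)[C@@H]2Cc2ccc(O[C@H](C(=O)O)[C@H](O)c3ccc(OCc4ccccc4)c(OC)c3)c(OC)c2)ccc1OCc1ccccc1
F3 | step 11 | tert-butyl 2-(4-{[(3R,4R)-4-(4-benzyloxy-3-methoxybenzyl)-2-oxotetrahydrofuran-3-yl]methyl}-2-methoxyphenoxy)acetate | COc1cc(C[C@H]2COC(=O)[C@@H]2Cc2ccc(OCC(=O)OC(C)(C)C)c(OC)c2)ccc1OCc1ccccc1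
F4 | step 11 | 2-(4-{[(3R,4R)-4-(4-benzyloxy-3-methoxybenzyl)-2-oxotetrahydrofuran-3-yl]methyl}-2-methoxyphenoxy)acetic acid | COc1cc(C[C@H]2COC(=O)[C@@H]2Cc2ccc(OCC(=O)O)c(OC)c2)ccc1OCc1ccccc1
F5 | step 11 | (S)-4-benzyl-3-[2-(4-{[(3R,4R)-4-(4-benzyloxy-3-methoxybenzyl)-2-oxotetrahydrofuran-3-yl]methyl}-2-methoxyphenoxy)acetyl]thiazolidine-2-thione | COc1cc(C[C@H]2COC(=O)[C@@H]2Cc2ccc(OCC(=O)N3[C@@H](Cc4ccccc4)CSC3=S)c(OC)c2)ccc1OCc1ccccc1
F6 | step 11 | (S)-4-benzyl-3-[(2S,3R)-3-(4-benzyloxy-3-methoxyphenyl)-2-(4-{[(3R,4R)-4-(4-benzyloxy-3-methoxybenzyl)-2-oxotetrahydrofuran-3-yl]methyl}-2-methoxyphenoxy)-3-hydroxypropanoyl]thiazolidine-2-thione | COc1cc(C[C@H]2COC(=O)[C@@H]2Cc2ccc(O[C@H](C(=O)N3[C@@H](Cc4ccccc4)CSC3=S)[C@H](O)c3ccc(OCc4ccccc4)c(OC)c3)c(OC)c2)ccc1OCc1ccccc1
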